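**Plan**

- Retrosynthesis: the C3 hydroxymethyl is traced back to a carboxyl (benzyl ester) and the ring C phenol to its benzyl ether. The C2–C3 bond of the dihydrobenzofuran is cut next, then the C3–C3a aryl–carbon bond, the O1–C2 bond (as the O–CH2 bond of a benzyl ether) and a C3a–I bond.
- Enabling feature: C2 is a benzylic ether carbon (bonded to O1 and ring C) and C3 carries ring A and a one-carbon oxygenated group. C2–C3 is therefore the bond that a ring A aryl(diazo)acetate carbene makes by inserting into a C–H of an ortho ring C benzyloxy group.
- Forward: the ring C benzyl bromide is made from syringaldehyde and methyl dihydroferulate is iodinated ortho to its OH. A Williamson ether then joins rings A and C through O1, and a palladium coupling with benzyl diazoacetate installs C3 with its carboxyl.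
- The only ring made, the dihydrofuran (O1–C2–C3–C3a–C7a), closes in the rhodium carbene C–H insertion. One hydrogenolysis then frees the acid and the phenol, and borane reduces the acid.
- Stereochemistry: C2 comes from a chiral dirhodium carboxylate catalyst that selects one enantiotopic benzylic hydrogen. C3 comes from base equilibration of the ester to trans, and both centres are carried unchanged to the (2S,3R) target.

Key step: step 7

Assumption: with phthalimido-carboxylate dirhodium catalysts the (R)-ligand series is taken to deliver the 2S ring carbon from 2-benzyloxyaryl diazoacetates; if a first run showed the opposite sense, the mirror-image catalyst Rh2(S-PTTL)4 would replace it and nothing else in the route would change.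

**Step 1**
Reactants: 1 syringaldehyde (4-hydroxy-3,5-dimethoxybenzaldehyde)
Product: 2 4-benzyloxy-3,5-dimethoxybenzaldehyde
Conditions: BnBr, K2CO3, DMF, 60 °C
Reagents that add atoms: benzyl bromide, BrCc1ccccc1
Why: Williamson ether synthesis, in which the phenoxide formed by K2CO3 displaces bromide from benzyl bromide in an SN2 reaction while the aldehyde stays inert and no stereocenter is formed.

**Step 2**
Reactants: 2 4-benzyloxy-3,5-dimethoxybenzaldehyde
Product: 3 (4-benzyloxy-3,5-dimethoxyphenyl)methanol
Conditions: NaBH4, MeOH, 0 °C
Reagents that add atoms: none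
Why: Borohydride reduction of an aromatic aldehyde to the benzylic alcohol is fast in methanol and leaves the aryl ethers untouched.

**Step 3**
Reactants: 3 (4-benzyloxy-3,5-dimethoxyphenyl)methanol
Product: 4 4-benzyloxy-3,5-dimethoxybenzyl bromide
Conditions: PBr3 (0.4 equiv), CH2Cl2, 0 °C; used without storage
Reagents that add atoms: phosphorus tribromide, BrP(Br)Br
Why: Bromination of a primary benzylic alcohol with PBr3 proceeds through a phosphite ester that bromide displaces in an SN2 step, and the aryl ethers survive the short exposure at 0 °C.

**Step 4**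
Reactants: 5 methyl 3-(4-hydroxy-3-methoxyphenyl)propanoate (methyl dihydroferulate)
Product: 6 methyl 3-(4-hydroxy-3-iodo-5-methoxyphenyl)propanoate
Conditions: I2 (1.0 equiv), NaHCO3, THF–H2O, 0 °C → rt
Reagents that add atoms: iodine, II
Why: Electrophilic aromatic iodination under bicarbonate buffering runs through the phenoxide, whose para position is blocked by the side chain and whose other ortho position carries OMe, so iodine should enter only at the free ortho carbon while the methyl ester is not hydrolysed.

**Step 5**
Reactants: 6 methyl 3-(4-hydroxy-3-iodo-5-methoxyphenyl)propanoate; 4 4-benzyloxy-3,5-dimethoxybenzyl bromide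
Product: 7 methyl 3-[4-(4-benzyloxy-3,5-dimethoxybenzyloxy)-3-iodo-5-methoxyphenyl]propanoate
Conditions: K2CO3, DMF, rt
Reagents that add atoms: none
Why: Williamson ether synthesis, in which the hindered but acidic 2-iodo-6-methoxyphenoxide is alkylated on oxygen by the reactive benzylic bromide in an SN2 reaction, the methyl ester and the aryl iodide being spectators.

**Step 6**
Reactants: 7 methyl 3-[4-(4-benzyloxy-3,5-dimethoxybenzyloxy)-3-iodo-5-methoxyphenyl]propanoate; 8 benzyl diazoacetate
Product: 9 benzyl 2-diazo-2-[2-(4-benzyloxy-3,5-dimethoxybenzyloxy)-3-methoxy-5-(3-methoxy-3-oxopropyl)phenyl]acetate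
Conditions: Pd(PPh3)4 (5 mol %, zerovalent palladium), Ag2CO3 (0.5 equiv), Et3N, toluene, rt, dark
Reagents that add atoms: none
Why: Palladium-catalysed cross-coupling of an aryl iodide with an acceptor diazoacetate with retention of the diazo group, in which oxidative addition of the C–I bond to zerovalent palladium, silver-assisted transfer of the deprotonated diazoacetate carbon to palladium and reductive elimination form the aryl–C(N2) bond at room temperature, below the temperature at which the product loses nitrogen.

**Step 7**
Reactants: 9 benzyl 2-diazo-2-[2-(4-benzyloxy-3,5-dimethoxybenzyloxy)-3-methoxy-5-(3-methoxy-3-oxopropyl)phenyl]acetate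
Product: 11 benzyl (2S,3S)-trans-2-(4-benzyloxy-3,5-dimethoxyphenyl)-7-methoxy-5-(3-methoxy-3-oxopropyl)-2,3-dihydrobenzofuran-3-carboxylate, via cis benzyl ester 10 (not isolated)
Conditions: Rh2(R-PTTL)4, dirhodium tetrakis[N-phthaloyl-(R)-tert-leucinate] (1 mol %, divalent rhodium), 4 Å MS, toluene, −60 °C, slow addition of 9; then DBU (0.5 equiv), rt → 50 °C
Reagents that add atoms: none
Why: Rh2(R-PTTL)4 takes N2 from 9 to give a donor/acceptor rhodium carbene at the future C3, which inserts in a concerted, asynchronous three-centre step (hydride-like C–H donation followed by C–C closure, with retention at carbon) into one C–H of the ortho OCH2 group; the closest known reaction type is the dirhodium-carboxylate-catalysed enantioselective intramolecular C–H insertion of 2-benzyloxyaryl diazoacetates to cis-2-aryl-2,3-dihydrobenzofuran-3-carboxylates. The dihydrofuran ring (O1–C2–C3–C3a–C7a) closes at C2–C3 by 1,5-insertion, the only mode within reach because the reacting C–H sits five atoms from the carbene carbon on an ortho tether. C2 is set by the catalyst, whose four phthalimido-tert-leucinate ligands shield one approach to the carbene so that only one of the two enantiotopic benzylic hydrogens is delivered, here taken to give 2S. C3 is first formed under kinetic control (cis ester 10) and is then equilibrated by DBU through the ester enolate to the trans ester 11, in which the C2 aryl group and the C3 ester lie on opposite faces; C2 has no acidifying group and is not touched, and beta-elimination of the ring oxygen from the enolate should be slow because it is the reverse of a 5-endo-trig closure. The step needs site selectivity for the tethered OCH2 over the benzyl ester CH2 (a 1,4 relationship), the ring C benzyl ether CH2, the methoxy groups and the side chain (none within intramolecular reach), which the ortho placement and the activation by the ether oxygen and electron-rich ring C secure, and it needs suppression of carbene dimerisation, which slow addition at low temperature secures.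

**Step 8**
Reactants: 11 benzyl (2S,3S)-trans-2-(4-benzyloxy-3,5-dimethoxyphenyl)-7-methoxy-5-(3-methoxy-3-oxopropyl)-2,3-dihydrobenzofuran-3-carboxylate
Product: 12 (2S,3S)-trans-2-(4-hydroxy-3,5-dimethoxyphenyl)-7-methoxy-5-(3-methoxy-3-oxopropyl)-2,3-dihydrobenzofuran-3-carboxylic acid
Conditions: H2 (1 atm), 10% Pd/C (palladium on carbon), EtOAc–MeOH, rt, stopped at full conversion
Reagents that add atoms: none
Why: Heterogeneous palladium-catalysed hydrogenolysis cleaves the O–CH2Ph bonds of the benzyl ester and the benzyl aryl ether under one atmosphere of hydrogen in neutral solvent, whereas the ring C2–O bond, a secondary benzylic ether held in a ring and flanked by the C3 substituent, should react far more slowly, and neither C2 nor C3 nor the methyl ester is touched.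

**Step 9**
Reactants: 12 (2S,3S)-trans-2-(4-hydroxy-3,5-dimethoxyphenyl)-7-methoxy-5-(3-methoxy-3-oxopropyl)-2,3-dihydrobenzofuran-3-carboxylic acid
Product: 13 methyl 3-[(2S,3R)-2-(4-hydroxy-3,5-dimethoxyphenyl)-3-(hydroxymethyl)-7-methoxy-2,3-dihydrobenzofuran-5-yl]propanoate (target)
Conditions: BH3·THF (3 equiv), THF, 0 °C → rt; MeOH quench, aqueous work-up
Reagents that add atoms: none
Why: Chemoselective borane reduction, in which the electrophilic borane converts the carboxylic acid into an acyloxyborane and reduces it to the primary alcohol much faster than it attacks the methyl ester, the phenol being only converted into a borate that the work-up cleaves; no bond at C2 or C3 is broken, and the C3 descriptor changes from S to R only because CH2OH ranks below C2 whereas the carboxyl ranked above it.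

**Compound list**

1 | syringaldehyde (4-hydroxy-3,5-dimethoxybenzaldehyde) | COc1cc(C=O)cc(OC)c1O | starting material
2 | 4-benzyloxy-3,5-dimethoxybenzaldehyde | COc1cc(C=O)cc(OC)c1OCc1ccccc1 | intermediate
3 | (4-benzyloxy-3,5-dimethoxyphenyl)methanol | COc1cc(CO)cc(OC)c1OCc1ccccc1 | intermediate
4 | 4-benzyloxy-3,5-dimethoxybenzyl bromide | COc1cc(CBr)cc(OC)c1OCc1ccccc1 | intermediate
5 | methyl 3-(4-hydroxy-3-methoxyphenyl)propanoate (methyl dihydroferulate) | COC(=O)CCc1ccc(O)c(OC)c1 | starting material
6 | methyl 3-(4-hydroxy-3-iodo-5-methoxyphenyl)propanoate | COC(=O)CCc1cc(I)c(O)c(OC)c1 | intermediate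
7 | methyl 3-[4-(4-benzyloxy-3,5-dimethoxybenzyloxy)-3-iodo-5-methoxyphenyl]propanoate | COC(=O)CCc1cc(I)c(OCc2cc(OC)c(OCc3ccccc3)c(OC)c2)c(OC)c1 | intermediate
8 | benzyl diazoacetate | [N-]=[N+]=CC(=O)OCc1ccccc1 | starting material
9 | benzyl 2-diazo-2-[2-(4-benzyloxy-3,5-dimethoxybenzyloxy)-3-methoxy-5-(3-methoxy-3-oxopropyl)phenyl]acetate | COC(=O)CCc1cc(OC)c(OCc2cc(OC)c(OCc3ccccc3)c(OC)c2)c(c1)C(=[N+]=[N-])C(=O)OCc1ccccc1 | intermediate
10 | benzyl (2S,3R)-cis-2-(4-benzyloxy-3,5-dimethoxyphenyl)-7-methoxy-5-(3-methoxy-3-oxopropyl)-2,3-dihydrobenzofuran-3-carboxylate | COC(=O)CCc1cc(OC)c2c(c1)[C@@H](C(=O)OCc1ccccc1)[C@@H](c1cc(OC)c(OCc3ccccc3)c(OC)c1)O2 | intermediate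
11 | benzyl (2S,3S)-trans-2-(4-benzyloxy-3,5-dimethoxyphenyl)-7-methoxy-5-(3-methoxy-3-oxopropyl)-2,3-dihydrobenzofuran-3-carboxylate | COC(=O)CCc1cc(OC)c2c(c1)[C@H](C(=O)OCc1ccccc1)[C@@H](c1cc(OC)c(OCc3ccccc3)c(OC)c1)O2 | intermediate
12 | (2S,3S)-trans-2-(4-hydroxy-3,5-dimethoxyphenyl)-7-methoxy-5-(3-methoxy-3-oxopropyl)-2,3-dihydrobenzofuran-3-carboxylic acid | COC(=O)CCc1cc(OC)c2c(c1)[C@H](C(=O)O)[C@@H](c1cc(OC)c(O)c(OC)c1)O2 | intermediate
13 | methyl 3-[(2S,3R)-2-(4-hydroxy-3,5-dimethoxyphenyl)-3-(hydroxymethyl)-7-methoxy-2,3-dihydrobenzofuran-5-yl]propanoate | COC(=O)CCc1cc(OC)c2c(c1)[C@H](CO)[C@@H](c1cc(OC)c(O)c(OC)c1)O2 | target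

**Step count and risks**

Total: 9 steps. Longest linear sequence: 8 steps (steps 1, 2, 3, 5, 6, 7, 8, 9 from syringaldehyde); the branch from methyl dihydroferulate is 6 steps.

Steps most likely to fail:

1. Step 7. The catalyst may not distinguish cleanly between the two enantiotopic hydrogens of a methylene group that carries a bulky, electron-rich aryl ring, so C2 could form with insufficient enantiomeric purity; DBU corrects C3 but cannot correct C2. Fallback: stereochemical purity at C2 would then be secured by classical resolution through a diastereomeric salt instead of by the catalyst alone. The fallback sets out from acid 12 of insufficient enantiomeric purity. It is combined with 1-phenylethylamine, of the handedness that crystallises with (2S,3S)-12, in ethanol–ethyl acetate to give 1-phenylethylammonium (2S,3S)-2-(4-hydroxy-3,5-dimethoxyphenyl)-7-methoxy-5-(3-methoxy-3-oxopropyl)-2,3-dihydrobenzofuran-3-carboxylate F1, which is recrystallised until its enantiomeric purity no longer rises. Partition between ethyl acetate and cold dilute HCl returns the route to 12, which goes on to step 9.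

2. Step 6. Transfer of the diazoacetate carbon to the ortho-alkoxy arylpalladium iodide and the reductive elimination may be slow, and palladium or silver may induce loss of nitrogen from the diazo compounds before coupling. Fallback: the aryl–carbon bond and the diazo group would be installed separately. Setting out from iodide 7, a Negishi-type coupling (Pd2(dba)3, XPhos, THF, rt) with the Reformatsky reagent bromo(2-benzyloxy-2-oxoethyl)zinc F2, made from benzyl bromoacetate and zinc dust, should give benzyl 2-[2-(4-benzyloxy-3,5-dimethoxybenzyloxy)-3-methoxy-5-(3-methoxy-3-oxopropyl)phenyl]acetate F3. Regitz diazo transfer onto F3 (4-acetamidobenzenesulfonyl azide, DBU, MeCN, 0 °C → rt) then returns the route to diazo ester 9.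

3. Step 9. The reduction may stall once the phenol and the acid have bound borane, the methyl ester may be attacked when excess borane is used to drive it, or the Lewis acid may promote ionisation at the C2 benzylic ether. Fallback: the acid would be activated as an electrophile and reduced with a nucleophilic hydride. Setting out from acid 12, isobutyl chloroformate and N-methylmorpholine in THF at −15 °C should acylate the carboxylate selectively over the hindered, un-ionised phenol to give the isobutyl carbonic mixed anhydride of 12 F4. Aqueous NaBH4 at 0 °C reduces F4 at the acyl carbon and leaves the methyl ester alone, returning the route to target 13.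

**Further compounds**

F1 | step 7 | 1-phenylethylammonium (2S,3S)-2-(4-hydroxy-3,5-dimethoxyphenyl)-7-methoxy-5-(3-methoxy-3-oxopropyl)-2,3-dihydrobenzofuran-3-carboxylate (the cation, a single enantiomer, is written and drawn without its stereodescriptor) | COC(=O)CCc1cc(OC)c2c(c1)[C@H](C(=O)[O-])[C@@H](c1cc(OC)c(O)c(OC)c1)O2.CC([NH3+])c1ccccc1
F2 | step 6 | bromo(2-benzyloxy-2-oxoethyl)zinc (Reformatsky reagent of benzyl bromoacetate) | Br[Zn]CC(=O)OCc1ccccc1
F3 | step 6 | benzyl 2-[2-(4-benzyloxy-3,5-dimethoxybenzyloxy)-3-methoxy-5-(3-methoxy-3-oxopropyl)phenyl]acetate | COC(=O)CCc1cc(OC)c(OCc2cc(OC)c(OCc3ccccc3)c(OC)c2)c(c1)CC(=O)OCc1ccccc1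
F4 | step 9 | isobutyl carbonic mixed anhydride of (2S,3S)-2-(4-hydroxy-3,5-dimethoxyphenyl)-7-methoxy-5-(3-methoxy-3-oxopropyl)-2,3-dihydrobenzofuran-3-carboxylic acid | COC(=O)CCc1cc(OC)c2c(c1)[C@H](C(=O)OC(=O)OCC(C)C)[C@@H](c1cc(OC)c(O)c(OC)c1)O2
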